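The numbers are assumed; the rest is arithmetic.

One decade, a factor of ten in rate, was my unit for this job. Electrophile and nucleophile give target and acid, the acid ties up nucleophile as protonated nucleophile, and electrophile also eats target to give side product.

    electrophile + nucleophile → acid set free + target (k1 = 8.02 × 10⁻⁴ M⁻¹ s⁻¹)
    nucleophile + acid set free ⇌ protonated nucleophile, settled at all times (K2 = 643 M⁻¹)
    electrophile + target → side product (k3 = 0.00164 M⁻¹ s⁻¹)

| setting | west | south-west | north-west | east |
|---|---|---|---|---|
| electrophile | 0.011 M | 0.011 M | 0.011 M | 0.011 M |
| nucleophile | 0.0165 M | 0.0165 M | 0.0165 M | 0.0165 M (fed, over 16.0 h) |
| remark | one stirred flow tank at steady state, fed with the mixture as stated, mean residence time 200 h | a closed flask charged with all of it at once and left for 20 h | one stirred flow tank at steady state, fed with the mixture as stated, mean residence time 20 h | a stirred flask in which nucleophile is dosed at a steady rate over 16.0 h without added volume, worked up at 20 h |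
| time |  | 20 h |  | 20 h |

- a species is counted by the electrophile in it: one side product counts as two
- the stated concentrations are those of everything mixed, before any reaction; amounts are the same in each set-up
- the feed brings no volume worth counting
- run time (south-west): 20 h

* the set-up with the highest amount of target at the outlet or at the end, in percent of the electrophile put in ("none" if the first two lie within 2 percentage points) (west / south-west / north-west / east / none)
* amount of target at the outlet or at the end, in percent of the electrophile put in, west
* amount of target at the outlet or at the end, in percent of the electrophile put in, south-west
* amount of target at the outlet or at the end, in percent of the electrophile put in, north-west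
* amount of target at the outlet or at the end, in percent of the electrophile put in, east

I reckoned the closed flask (south-west). Its first step starts at 5.24 × 10⁻⁴ M h⁻¹. Two factors slow it: the share of electrophile left and the share of nucleophile still free. At the start the acid's binding constant times the nucleophile is 11, so nearly all of the acid takes a nucleophile, and I counted two nucleophile lost per turn of the first step. The selectivity factor, the loss constant over the making constant, is twice, and I took it as two, so it cancels against that cost. Target then turns from gain to loss when free nucleophile has fallen by a factor e, the base of natural logarithms, which is 0.434 decade. My carried quantity is the turning yield, the target at that turn in percent of the electrophile charged: 27.6%. By then 47.4% of the electrophile has gone through the first step and 32.8% of the electrophile charged is left, about a third. The rate has therefore fallen by a factor 8.29, or 0.919 decade. If the rate falls evenly in decades, the turn comes near 23.9 h, later than 20 h, so I expected the closed flask to end close below the turning yield.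

The forecast chose south-west, with 18% for west, 27% for south-west, 18.5% for north-west and 22% for east: “The closed flask wins because all the nucleophile is free from the start”. My turning yield stands above its south-west figure, inside its range up to 29%.

The simulation gave south-west as best, with 18.1% for west, 27.7% for south-west, 18.5% for north-west and 22.7% for east.

Neither batch flask had come to rest at 20 h. South-west stood 0.10 percentage points from the turning yield, and left until 200 h it lost 1.3 points, ending at 26.4%. East, the dosed flask, still held 57.9% of its electrophile at 20 h, stood 4.9 points below the turning yield, and gained 3.2 points by 200 h, still below it. At 200 h south-west read 26.4% and east 25.9%, a gap of 0.50 points, inside the margin of 2 points.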